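| flask | substrate | partner | remark | time |
|---|---|---|---|---|
| west | 10 mM | 10 mM | run made earlier |  |
| north-west | 10 mM | 40 mM | run made earlier |  |
| north | 20 mM | 20 mM | run made earlier |  |
| flask | 10 mM | 20.0 mM |  | 12 d |

| run | time / d | other mono adduct / % | mono adduct / % |
|---|---|---|---|
| west | 1.67 | 32 | 0 |
| west | 3.00 | 32 | 2 |
| west | 5.00 | 30 | 0 |
| west | 6.00 | 33 | 0 |
| west | 8.00 | 30 | 0 |
| west | 10.0 | 29 | 1 |
| west | 12.0 | 29 | 0 |
| north-west | 1.04 | 2 | 1 |
| north-west | 1.67 | 6 | 1 |
| north-west | 2.00 | 2 | 0 |
| north-west | 3.00 | 2 | 0 |
| north-west | 5.00 | 3 | 0 |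
| north-west | 8.00 | 3 | 1 |
| north-west | 12.0 | 4 | 3 |
| north | 1.04 | 33 | 0 |
| north | 3.00 | 34 | 0 |
| north | 6.00 | 31 | 2 |
| north | 8.00 | 30 | 0 |
| north | 12.0 | 32 | 0 |

(each reading ± 1.5 percentage points)

- equivalents of partner to substrate, everything else as given, that leave most other mono adduct at 12 d
- the amount of other mono adduct then, in percent of the substrate charged
- the amount of other mono adduct with the amounts as given

Take the ratio of two rates in the west run. Up to the first reading, other mono adduct (N) appears at a mean of at least 0.192 d⁻¹ of the substrate charge. From there to the last reading it drifts down at 0.00290 d⁻¹, so the rate has dropped by a factor of about 66.2, and that drift is 3 percentage points against a scatter of 1.5 points per reading. Stop counting days, then, and count partner charged as the clock of these runs.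

Going from the west run to the north-west run raises partner from 10 mM to 40 mM, and mean N falls from 30.7% to 3.14%. Define the dose share φ, a selectivity: N lost per unit of further partner charged, 0.0919. Two doses give a single φ and cannot test whether it drifts, so holding it constant is an assumption of this reckoning. The flask carries 10.0 mM more partner than the west run on the same substrate, so my reckoning for it is 21.5%.

The forecast reads the runs as “fast equilibrium, not slow kinetics”. It gives 31.5% at 1.07 equiv, and 18% as charged, which is less than my figure.

The flask gives 22.4% as charged, and the best recipe gives 35.0% at 1.26 equiv.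

    crystals ⇌ released group, rate k1*(cs1 - [released group]) while solid is left; crystals form when [released group] > cs1 (solubility = 5.30 mM, k = 0.0168 s⁻¹)
    partner + mono adduct → bis adduct + released group (k = 0.0814 L mol⁻¹ s⁻¹)
    partner → decomposed reagent (k = 8.58 × 10⁻⁵ s⁻¹)
    substrate + partner → mono adduct + released group (k = 0.118 L mol⁻¹ s⁻¹)
    substrate + partner → other mono adduct + released group (k = 0.0807 L mol⁻¹ s⁻¹)
    mono adduct + released group → side product (k = 0.255 L mol⁻¹ s⁻¹)
    partner + other mono adduct → bis adduct + released group (k = 0.00926 L mol⁻¹ s⁻¹)

Apply φ to the neighbour flask with 34 mM of partner, 3.40 equiv against 10 mM of substrate. It lies 24.0 mM past the west run, so the reckoning gives 8.66%, which is 2 points above what that neighbour holds at 12.0 d. In the flask itself the same line fell 0.90 points below the result. That neighbour ends with 67.5% as bis adduct, 25.8% as side product and 6.62% as other mono adduct.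

(The numbers in the tables were computed for an exercise.)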